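**Plan**

Cuts: first the C12'–S bond (thioacetate for bromide), then the C6–C1' bond between the 4-pyranone ring and the allylic CH2. The ring half is cut further at O–CH3 on C2, O1–C2, C5–C6 and C3–C4, and the chain half at C1'–C2' and C3'–CH3.
Ring half, forward: methyl methoxyacetate is C-acylated (C3–C4) and the β-keto ester dianion is formylated (C5–C6). Lactonisation closes O1–C2 to a 4-hydroxy-2-pyranone, and base-free O-methylation turns this ring into 2,3-dimethoxy-5-methyl-4-pyranone.
Chain half, forward: 10-undecyn-1-ol gives the E-allylic alcohol by carboalumination and hydroxymethylation, then the allyl/alkyl dibromide. No protecting group is used.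
Enabling feature: C2, C3 and C5 of the pyranone ring are substituted, so C6 carries the only ring hydrogen. It sits next to O1 and is the β-carbon of the vinylogous ester O1–C6=C5–C4=O, so it can be metalated directly and joined to C1' without halogen, tin or any other activating group on the ring.
Stereochemistry: there is no stereocentre. The E C2'=C3' double bond comes from the syn-carboalumination and is carried through the coupling with retention.

Key step: step 6

Assumption: ring atoms are O1 and C2–C6 of the target pyranone, chain atoms C1'–C12' are counted from the ring, TMP stands for 2,2,6,6-tetramethylpiperidin-1-yl, and the amide bases are taken as commercial solutions.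

**Step 1**
Reactants: 1 methyl methoxyacetate; 2 propionyl chloride
Product: 4 methyl 2-methoxy-3-oxopentanoate, via lithium enolate 3 (not isolated)
Conditions: 1 (2.0 equiv), LiN(iPr)2 (2.0 equiv), THF, −78 °C; 2 (1.0 equiv), −78 °C; 1 M HCl
Reagents that add atoms: none
Why: Crossed Claisen-type C-acylation of a preformed ester lithium enolate by an acid chloride; the second equivalent of enolate takes up the acidic proton of the β-keto ester and so stops further acylation, and the new C2 stereocentre is racemic, labile and lost in step 2.

**Step 2**
Reactants: 4 methyl 2-methoxy-3-oxopentanoate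
Product: 7 4-hydroxy-3-methoxy-5-methyl-2H-pyran-2-one, via dilithio dianion 5 (not isolated), via formyl keto ester 6 (not isolated)
Conditions: LiN(iPr)2 (2.2 equiv), THF, −78 to 0 °C; HCO2Me, −78 °C to rt; 1 M HCl; then DBU (1.2 equiv), toluene, rt to 60 °C; 1 M HCl
Reagents that add atoms: methyl formate COC=O
Why: γ-Selective acylation of a β-keto ester dianion (the last-formed, more reactive C4 carbanion attacks methyl formate) followed by DBU-mediated lactonisation of the enol oxygen onto the methyl ester, the standard closure of 3,5-dioxo esters to 4-hydroxy-2-pyranones; both sp3 centres become sp2.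

**Step 3**
Reactants: 7 4-hydroxy-3-methoxy-5-methyl-2H-pyran-2-one
Product: 9 2,3-dimethoxy-5-methyl-4H-pyran-4-one, via pyrylium triflate 8 (not isolated)
Conditions: MeOTf (1.5 equiv), CH2Cl2, rt; sat. aq NaHCO3
Reagents that add atoms: methyl trifluoromethanesulfonate COS(=O)(=O)C(F)(F)F
Why: Base-free O-alkylation of the neutral 4-hydroxy-2-pyranone by a hard methyl donor takes place at the most basic site, the C2 carbonyl oxygen, because this gives the aromatic pyrylium ion 8, and loss of the O4 proton then leaves the 2-methoxy-4-pyranone, a well-precedented regiospecific route to α-methoxy-γ-pyrones.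

**Step 4**
Reactants: 10 10-undecyn-1-ol
Product: 13 (E)-3-methyldodec-2-ene-1,12-diol, via alkenylalane 11 (not isolated), via lithium aluminate 12 (not isolated)
Conditions: AlMe3 (3.5 equiv), Cp2ZrCl2 (0.25 equiv), CH2Cl2, 0 °C to rt; volatiles removed; n-BuLi, hexane, 0 °C; (CH2O)n, THF, rt; 1 M HCl, 0 °C
Reagents that add atoms: trimethylaluminium C[Al](C)C; paraformaldehyde (as formaldehyde) C=O
Why: Zirconium-catalysed syn-carboalumination of a terminal alkyne (Negishi carboalumination) puts CH3 on the internal and aluminium on the terminal carbon on the same face, the hydroxyl group being masked in the flask as its aluminium alkoxide, and the aluminate is hydroxymethylated by formaldehyde with retention, which fixes the E geometry.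

**Step 5**
Reactants: 13 (E)-3-methyldodec-2-ene-1,12-diol
Product: 14 (E)-1,12-dibromo-3-methyldodec-2-ene
Conditions: CBr4 (2.4 equiv), PPh3 (2.5 equiv), CH2Cl2, −20 to 0 °C
Reagents that add atoms: tetrabromomethane BrC(Br)(Br)Br
Why: Double Appel reaction in which both primary alkoxyphosphonium ions are displaced by bromide in SN2 fashion at low temperature, without allylic transposition or change of the alkene geometry.

**Step 6**
Reactants: 9 2,3-dimethoxy-5-methyl-4H-pyran-4-one; 14 (E)-1,12-dibromo-3-methyldodec-2-ene
Product: 16 6-[(2E)-12-bromo-3-methyldodec-2-en-1-yl]-2,3-dimethoxy-5-methyl-4H-pyran-4-one, via bis(pyranonyl)zinc 15 (not isolated)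
Conditions: Zn(TMP)2·2MgCl2·2LiCl (0.6 equiv), THF, 0 °C to rt; then 14 (0.9 equiv), Pd(PPh3)4 (3 mol %), 0 °C to rt; sat. aq NH4Cl
Reagents that add atoms: none
Why: The hindered zinc amide, helped by MgCl2 bound to the C4 carbonyl oxygen, removes the only ring hydrogen (C6–H, next to O1 and β to C4=O) without adding to the electrophilic C2 or C6, which gives the C6–zinc compound 15. Zerovalent palladium then ionises only the allylic C1'–Br bond of 14 to a π-allyl complex, the pyranonyl group passes from zinc to palladium, and inner-sphere reductive elimination at the unsubstituted CH2 terminus forms C6–C1' (Negishi-type allylation). The closest known reaction types are the zincation of chromones and related 4-pyranones at the carbon next to the ring oxygen with TMP-zinc bases followed by cross-coupling, and the regio- and stereospecific palladium-catalysed coupling of arylzinc reagents with geranyl-type halides. No ring is closed and no stereocentre is formed, and the E geometry set in step 4 is kept because syn/anti exchange of the π-allyl unit would have to pass through a tertiary σ-allyl palladium species. The step needs site selectivity between two C–Br bonds (the unactivated primary C12'–Br does not add to Pd(PPh3)4 at room temperature), linear rather than branched coupling (secured by the fully substituted C3') and no migration of the double bond. The last point is secured by the low basicity of organozinc species, which leave the new, doubly activated C1'H2 group untouched.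

**Step 7**
Reactants: 16 6-[(2E)-12-bromo-3-methyldodec-2-en-1-yl]-2,3-dimethoxy-5-methyl-4H-pyran-4-one
Product: 17 lehualide C
Conditions: KSC(O)CH3 (1.2 equiv), DMF, 0 °C to rt
Reagents that add atoms: potassium thioacetate CC(=O)[S-].[K+]
Why: SN2 displacement of the primary bromide by the soft and almost non-basic thioacetate ion, so that the skipped double bond, the acidic C1'H2 group and the two methoxy groups of the pyranone should stay untouched.

**Compound list**

1 | methyl methoxyacetate | COCC(=O)OC | starting material
2 | propionyl chloride | CCC(=O)Cl | starting material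
3 | lithium enolate of methyl methoxyacetate (formed in the flask) | [Li+].COC=C([O-])OC | intermediate
4 | methyl 2-methoxy-3-oxopentanoate (racemic, labile centre) | CCC(=O)C(OC)C(=O)OC | intermediate
5 | dilithium dianion of 4 (formed in the flask) | [Li+].[Li+].CC=C([O-])C(OC)=C([O-])OC | intermediate
6 | methyl 2-methoxy-4-methyl-3,5-dioxopentanoate (keto/enol mixture, formed in the flask) | COC(=O)C(OC)C(=O)C(C)C=O | intermediate
7 | 4-hydroxy-3-methoxy-5-methyl-2H-pyran-2-one | COc1c(O)c(C)coc1=O | intermediate
8 | 4-hydroxy-2,3-dimethoxy-5-methylpyrylium trifluoromethanesulfonate (formed in the flask) | COc1c(O)c(C)c[o+]c1OC.[O-]S(=O)(=O)C(F)(F)F | intermediate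
9 | 2,3-dimethoxy-5-methyl-4H-pyran-4-one | COc1occ(C)c(=O)c1OC | intermediate
10 | 10-undecyn-1-ol | C#CCCCCCCCCCO | starting material
11 | (E)-alkenyl(dimethyl)alane with dimethylaluminium alkoxide terminus (formed in the flask) | C[Al](C)/C=C(\C)CCCCCCCCCO[Al](C)C | intermediate
12 | lithium butyl(dimethyl)[(E)-alkenyl]aluminate of 11 (formed in the flask) | [Li+].CCCC[Al-](C)(C)/C=C(\C)CCCCCCCCCO[Al](C)C | intermediate
13 | (E)-3-methyldodec-2-ene-1,12-diol | OC/C=C(\C)CCCCCCCCCO | intermediate
14 | (E)-1,12-dibromo-3-methyldodec-2-ene | BrC/C=C(\C)CCCCCCCCCBr | intermediate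
15 | bis(5,6-dimethoxy-3-methyl-4-oxo-4H-pyran-2-yl)zinc (formed in the flask) | COc1oc([Zn]c2oc(OC)c(OC)c(=O)c2C)c(C)c(=O)c1OC | intermediate
16 | 6-[(2E)-12-bromo-3-methyldodec-2-en-1-yl]-2,3-dimethoxy-5-methyl-4H-pyran-4-one | COc1oc(C/C=C(\C)CCCCCCCCCBr)c(C)c(=O)c1OC | intermediate
17 | lehualide C, S-[(10E)-12-(5,6-dimethoxy-3-methyl-4-oxo-4H-pyran-2-yl)-10-methyldodec-10-en-1-yl] ethanethioate | COc1oc(C/C=C(\C)CCCCCCCCCSC(C)=O)c(C)c(=O)c1OC | target

**Step count**

Total step count: 7. Longest linear sequence: 5 steps (1, 2, 3, 6, 7).

**Steps most likely to fail**

Step 6. The donor-substituted ring may be zincated slowly or incompletely. The metalated pyranone may break down or condense with itself. Part of the coupling may occur at the tertiary allyl terminus, or the double bond may drift into conjugation.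

The fallback sets out from 9 and replaces the one-pot metalation and coupling by an isolable nucleophile and a neutral coupling. A short deprotonation with LiN(iPr)2 in THF at −78 °C and immediate quench with Bu3SnCl should give 2,3-dimethoxy-5-methyl-6-(tributylstannyl)-4H-pyran-4-one F1. Stille coupling of F1 with 14 (Pd2(dba)3, AsPh3, THF, 50 °C), free of base and of basic organometal species, comes back to the route at 16.

Step 2. Proton exchange between the dianion and the formylated product may stop the acylation early. The free formyl compound may condense with itself, and the lactonisation may be sluggish.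

The fallback sets out from 1 (through its enolate 3) and brings the C6 carbon in as a masked formyl group inside the acyl donor. Ethyl 1-propenyl ether and oxalyl chloride should give (E)-4-ethoxy-3-methyl-2-oxobut-3-enoyl chloride F2. Heating to about 120 °C should decarbonylate it to (E)-3-ethoxy-2-methylprop-2-enoyl chloride F3. Acylation of enolate 3 with F3 at −78 °C should give methyl (E)-5-ethoxy-2-methoxy-4-methyl-3-oxopent-4-enoate F4. Aqueous acid (H2SO4, THF, warm) cleaves the enol ether and closes the lactone, and the route is rejoined at 7.

Step 3. Proton exchange with the basic product may create the ambident pyranonate, so that methyl transfer to O4 or double methylation erodes the regiochemistry.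

The fallback sets out from 7 and blocks O4 with a group that cannot be exchanged as a proton. TBSCl and imidazole in DMF should give 4-(tert-butyldimethylsilyloxy)-3-methoxy-5-methyl-2H-pyran-2-one F5. MeOTf in CH2Cl2 can then only reach the C2 carbonyl oxygen, giving 4-(tert-butyldimethylsilyloxy)-2,3-dimethoxy-5-methylpyrylium trifluoromethanesulfonate F6. Aqueous NaHCO3 removes the silyl group and comes back to the route at 9.

**Further compounds**

F1 | step 6 | 2,3-dimethoxy-5-methyl-6-(tributylstannyl)-4H-pyran-4-one | CCCC[Sn](CCCC)(CCCC)c1oc(OC)c(OC)c(=O)c1C
F2 | step 2 | (E)-4-ethoxy-3-methyl-2-oxobut-3-enoyl chloride | CCO/C=C(\C)C(=O)C(=O)Cl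
F3 | step 2 | (E)-3-ethoxy-2-methylprop-2-enoyl chloride | CCO/C=C(\C)C(=O)Cl
F4 | step 2 | methyl (E)-5-ethoxy-2-methoxy-4-methyl-3-oxopent-4-enoate | CCO/C=C(\C)C(=O)C(OC)C(=O)OC
F5 | step 3 | 4-(tert-butyldimethylsilyloxy)-3-methoxy-5-methyl-2H-pyran-2-one | COc1c(O[Si](C)(C)C(C)(C)C)c(C)coc1=O
F6 | step 3 | 4-(tert-butyldimethylsilyloxy)-2,3-dimethoxy-5-methylpyrylium trifluoromethanesulfonate | COc1c(O[Si](C)(C)C(C)(C)C)c(C)c[o+]c1OC.[O-]S(=O)(=O)C(F)(F)F
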